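**Plan**

- Retrosynthesis: the benzyl, ethyl and silyl groups come off last. Ring E of unit 2 is cut at O1''–C2'' and C4''–C4a'' back to an ortho-formylated ring D phenol and 4-benzyloxyphenylacetylene. Ring D is cut at C8''–C8a'' and C6''–C7'' (with the C4a''–C8a'' closure) into an aryl silyl ynol ether on C3' and 3-ethoxycyclobutenone. The ynol ether goes back to a 3'-bromoflavone (unit 1) from dibenzyl phloroacetophenone and 5-bromoveratraldehyde.
- Enabling feature: ring D is a phloroglucinol in which C8'', the carbon bonded to C3' of ring B, lies between the oxygen-bearing C7'' and C8a'' and para to C5''–O. An alkoxyvinylketene and an aryl ynol ether assemble exactly this 1-hydroxy-2-aryl-3,5-dioxy pattern.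
- Forward order: rings A and C are closed onto ring B (steps 1–3), the alkyne and its siloxy group are placed at C3' (steps 4–6), ring D is made by benzannulation (step 7), ring E by ortho-formylation, alkynylation, oxidation and 6-endo closure (steps 8–11), then deprotection (steps 12–13).
- Stereochemistry: the target has no stereocentre, so only regiochemistry matters. The ethoxy group para to C8'' allows ring E to close only in the 8-aryl (not 6-aryl) sense.

Key step: step 7

Remark: the C3'–C8'' biaryl axis carries no descriptor in the target and is treated as configurationally undefined; the sp3 centres of 13 and 19 are racemic and are erased later.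

**Route**

Step 1
Reactants: 1 2,4,6-trihydroxyacetophenone
Product: 2 1-[2,4-bis(benzyloxy)-6-hydroxyphenyl]ethanone
Conditions: BnBr (2.05 equiv), K2CO3, DMF, 0 °C → rt
Reagents that add atoms: benzyl bromide, BrCc1ccccc1
Why: Williamson etherification, in which the hydroxyl hydrogen-bonded to the acetyl carbonyl is the least nucleophilic and should stay free while the other two are benzylated.

Step 2
Reactants: 2 1-[2,4-bis(benzyloxy)-6-hydroxyphenyl]ethanone; 3 3-bromo-4,5-dimethoxybenzaldehyde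
Product: 4 (E)-1-[2,4-bis(benzyloxy)-6-hydroxyphenyl]-3-(3-bromo-4,5-dimethoxyphenyl)prop-2-en-1-one
Conditions: KOH, EtOH/THF, rt
Reagents that add atoms: none
Why: Claisen–Schmidt condensation of the acetophenone enolate with a non-enolizable aldehyde, the E1cB dehydration giving the E-enone.

Step 3
Reactants: 4 (E)-1-[2,4-bis(benzyloxy)-6-hydroxyphenyl]-3-(3-bromo-4,5-dimethoxyphenyl)prop-2-en-1-one
Product: 5 5,7-bis(benzyloxy)-2-(3-bromo-4,5-dimethoxyphenyl)chromen-4-one
Conditions: I2 (cat.), DMSO, 130 °C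
Reagents that add atoms: none
Why: Oxidative cyclization of a 2'-hydroxychalcone (oxa-Michael closure, then iodine-mediated dehydrogenation with DMSO as terminal oxidant), where the single free hydroxyl allows only one flavone and the aryl bromide and benzyl ethers are spectators.

Step 4
Reactants: 5 5,7-bis(benzyloxy)-2-(3-bromo-4,5-dimethoxyphenyl)chromen-4-one
Product: 6 5,7-bis(benzyloxy)-2-{3,4-dimethoxy-5-[(trimethylsilyl)ethynyl]phenyl}chromen-4-one
Conditions: Me3SiC≡CH, PdCl2(PPh3)2 (5 mol %), CuI (10 mol %), Et3N, DMF, 80 °C, sealed tube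
Reagents that add atoms: trimethylsilylacetylene, C#C[Si](C)(C)C
Why: Sonogashira coupling at the only carbon–halogen bond, which places the alkyne on the unhindered side of what later becomes the crowded C3'–C8'' axis.

Step 5
Reactants: 6 5,7-bis(benzyloxy)-2-{3,4-dimethoxy-5-[(trimethylsilyl)ethynyl]phenyl}chromen-4-one
Product: 7 5,7-bis(benzyloxy)-2-(3-ethynyl-4,5-dimethoxyphenyl)chromen-4-one
Conditions: K2CO3 (cat.), MeOH/CH2Cl2, rt
Reagents that add atoms: none
Why: Methanolysis of the alkynyl C–Si bond under mild base, which the flavone and the ethers tolerate.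

Step 6
Reactants: 7 5,7-bis(benzyloxy)-2-(3-ethynyl-4,5-dimethoxyphenyl)chromen-4-one
Product: 10 5,7-bis(benzyloxy)-2-{3,4-dimethoxy-5-[(triisopropylsiloxy)ethynyl]phenyl}chromen-4-one, via lithium acetylide 8 (not isolated), via lithium ynolate 9 (not isolated)
Conditions: LiN(SiMe3)2, THF, −78 °C; LiOOtBu (from tBuOOH and LiN(SiMe3)2), −78 → 0 °C; iPr3SiCl, −78 °C → rt; chromatography on Et3N-deactivated silica
Reagents that add atoms: tert-butyl hydroperoxide (used as its lithium salt), CC(C)(C)OO; triisopropylsilyl chloride, CC(C)[Si](Cl)(C(C)C)C(C)C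
Why: Electrophilic oxygen transfer from lithium tert-butyl peroxide to the lithium acetylide gives the ynolate, which the bulky silyl chloride should trap on oxygen; the amide base cannot deprotonate the flavone, and the 5-benzyloxy-flanked, doubly donor-substituted chromone carbonyl should add acetylide only slowly at these temperatures.

Step 7
Reactants: 10 5,7-bis(benzyloxy)-2-{3,4-dimethoxy-5-[(triisopropylsiloxy)ethynyl]phenyl}chromen-4-one; 11 3-ethoxycyclobut-2-en-1-one
Product: 16 5,7-bis(benzyloxy)-2-{3-[4-ethoxy-2-hydroxy-6-(triisopropylsiloxy)phenyl]-4,5-dimethoxyphenyl}chromen-4-one, via ethoxyvinylketene 12 (not isolated), via vinylcyclobutenone 13 (not isolated), via dienylketene 14 (not isolated), via cyclohexadienone 15 (not isolated)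
Conditions: 11 (1.3–1.5 equiv, added in portions), toluene, 80 → 100 °C, argon
Reagents that add atoms: none
Why: Thermal four-electron ring opening of 11 gives ethoxyvinylketene 12, whose ketene C=C undergoes [2+2] cycloaddition with ynol ether 10 (forming C8''–C8a'' and C6''–C7'') to give vinylcyclobutenone 13; a second four-electron opening gives dienylketene 14, whose six-electron electrocyclization re-forms C4a''–C8a'', and enolization of cyclohexadienone 15 gives phenol 16. The closest known reaction type is the Danheiser benzannulation of cyclobutenones with triisopropylsiloxyalkynes to resorcinol monosilyl ethers; the 3-ethoxy group only adds the third oxygen. Ring D is closed by the thermal disrotatory six-electron electrocyclization of the dienylketene, not by the cycloaddition. No stereocentre remains, because the sp3 carbon of 13 and the CH2 of 15 are lost on ring opening and tautomerization. The step needs regiocontrol in the ketene–alkyne [2+2] and chemoselectivity for the ynol ether over the chromone enone: the oxygen lone pair makes the aryl-bearing alkyne carbon the nucleophile toward the ketene carbonyl carbon, so the aryl group ends between the free hydroxyl and the silyl ether with ethoxy para to it, and the electron-rich alkyne is by far the best ketenophile present.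

Step 8
Reactants: 16 5,7-bis(benzyloxy)-2-{3-[4-ethoxy-2-hydroxy-6-(triisopropylsiloxy)phenyl]-4,5-dimethoxyphenyl}chromen-4-one
Product: 17 5,7-bis(benzyloxy)-2-{3-[4-ethoxy-3-formyl-2-hydroxy-6-(triisopropylsiloxy)phenyl]-4,5-dimethoxyphenyl}chromen-4-one
Conditions: MgCl2 (anhydrous), Et3N, (CH2O)n, MeCN, reflux
Reagents that add atoms: paraformaldehyde (formaldehyde), C=O
Why: Casnati–Skattebøl ortho-formylation, in which the magnesium phenoxide delivers formaldehyde to the only free ortho carbon (C4a'') and a second formaldehyde oxidizes the benzylic alkoxide by hydride transfer, without the Lewis acids that a Fries route would need.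

Step 9
Reactants: 17 5,7-bis(benzyloxy)-2-{3-[4-ethoxy-3-formyl-2-hydroxy-6-(triisopropylsiloxy)phenyl]-4,5-dimethoxyphenyl}chromen-4-one; 18 1-(benzyloxy)-4-ethynylbenzene
Product: 19 5,7-bis(benzyloxy)-2-{3-[3-{3-[4-(benzyloxy)phenyl]-1-hydroxyprop-2-yn-1-yl}-4-ethoxy-2-hydroxy-6-(triisopropylsiloxy)phenyl]-4,5-dimethoxyphenyl}chromen-4-one (racemic carbinol)
Conditions: 18 (3 equiv), EtMgBr (3 equiv), THF, 0 °C → rt; then 17, 0 °C → rt; aq NH4Cl
Reagents that add atoms: none
Why: Addition of an alkynyl Grignard reagent to the magnesium-chelated salicylaldehyde, a reagent too weak to attack the chromone, giving a racemic carbinol whose centre is removed in step 10.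

Step 10
Reactants: 19 5,7-bis(benzyloxy)-2-{3-[3-{3-[4-(benzyloxy)phenyl]-1-hydroxyprop-2-yn-1-yl}-4-ethoxy-2-hydroxy-6-(triisopropylsiloxy)phenyl]-4,5-dimethoxyphenyl}chromen-4-one
Product: 20 5,7-bis(benzyloxy)-2-{3-[3-{3-[4-(benzyloxy)phenyl]prop-2-ynoyl}-4-ethoxy-2-hydroxy-6-(triisopropylsiloxy)phenyl]-4,5-dimethoxyphenyl}chromen-4-one
Conditions: MnO2 (activated, excess), CH2Cl2, rt
Reagents that add atoms: none
Why: Oxidation of a benzylic, propargylic alcohol by MnO2, a standard way to ortho-hydroxyaryl ynones that leaves benzyl and silyl ethers untouched.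

Step 11
Reactants: 20 5,7-bis(benzyloxy)-2-{3-[3-{3-[4-(benzyloxy)phenyl]prop-2-ynoyl}-4-ethoxy-2-hydroxy-6-(triisopropylsiloxy)phenyl]-4,5-dimethoxyphenyl}chromen-4-one
Product: 22 5,7-bis(benzyloxy)-2-{3-[2-(4-benzyloxyphenyl)-5-ethoxy-4-oxo-7-(triisopropylsiloxy)chromen-8-yl]-4,5-dimethoxyphenyl}chromen-4-one, via enaminone 21 (not isolated)
Conditions: Et2NH, EtOH, reflux
Reagents that add atoms: none
Why: Amine-mediated cyclization of an ortho-hydroxyaryl ynone, where conjugate addition of Et2NH gives the enaminone and the C8a'' hydroxyl then displaces the amine by addition–elimination, so that the 6-endo flavone and not the 5-exo aurone should form.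

Step 12
Reactants: 22 5,7-bis(benzyloxy)-2-{3-[2-(4-benzyloxyphenyl)-5-ethoxy-4-oxo-7-(triisopropylsiloxy)chromen-8-yl]-4,5-dimethoxyphenyl}chromen-4-one
Product: 23 5,7-bis(benzyloxy)-2-{3-[2-(4-benzyloxyphenyl)-5-ethoxy-7-hydroxy-4-oxochromen-8-yl]-4,5-dimethoxyphenyl}chromen-4-one
Conditions: Bu4NF, AcOH, THF, 0 °C
Reagents that add atoms: none
Why: Fluoride cleavage of the aryl silyl ether, buffered with acetic acid so that the flavones are not exposed to a basic phenoxide medium.

Step 13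
Reactants: 23 5,7-bis(benzyloxy)-2-{3-[2-(4-benzyloxyphenyl)-5-ethoxy-7-hydroxy-4-oxochromen-8-yl]-4,5-dimethoxyphenyl}chromen-4-one
Product: 24 5'-methoxybilobetin
Conditions: BCl3 (excess), C6HMe5, CH2Cl2, −78 → 0 °C, then rt until the ethyl ether is gone; MeOH quench
Reagents that add atoms: none
Why: Lewis acid ether cleavage, in which BCl3 with pentamethylbenzene as cation trap removes the three benzyl groups at low temperature and, through the six-membered boron chelate with the C4'' carbonyl, the peri 5''-ethyl ether, while the non-chelated 4'- and 5'-methyl ethers of ring B should survive.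

**Compound list**

1 | 2,4,6-trihydroxyacetophenone | CC(=O)c1c(O)cc(O)cc1O | starting material
2 | 1-[2,4-bis(benzyloxy)-6-hydroxyphenyl]ethanone | CC(=O)c1c(O)cc(OCc2ccccc2)cc1OCc1ccccc1 | intermediate
3 | 3-bromo-4,5-dimethoxybenzaldehyde (5-bromoveratraldehyde) | COc1cc(C=O)cc(Br)c1OC | starting material
4 | (E)-1-[2,4-bis(benzyloxy)-6-hydroxyphenyl]-3-(3-bromo-4,5-dimethoxyphenyl)prop-2-en-1-one | COc1cc(/C=C/C(=O)c2c(O)cc(OCc3ccccc3)cc2OCc2ccccc2)cc(Br)c1OC | intermediate
5 | 5,7-bis(benzyloxy)-2-(3-bromo-4,5-dimethoxyphenyl)chromen-4-one | COc1cc(-c2cc(=O)c3c(OCc4ccccc4)cc(OCc4ccccc4)cc3o2)cc(Br)c1OC | intermediate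
6 | 5,7-bis(benzyloxy)-2-{3,4-dimethoxy-5-[(trimethylsilyl)ethynyl]phenyl}chromen-4-one | COc1cc(-c2cc(=O)c3c(OCc4ccccc4)cc(OCc4ccccc4)cc3o2)cc(C#C[Si](C)(C)C)c1OC | intermediate
7 | 5,7-bis(benzyloxy)-2-(3-ethynyl-4,5-dimethoxyphenyl)chromen-4-one | COc1cc(-c2cc(=O)c3c(OCc4ccccc4)cc(OCc4ccccc4)cc3o2)cc(C#C)c1OC | intermediate
8 | lithium acetylide of 7 | COc1cc(-c2cc(=O)c3c(OCc4ccccc4)cc(OCc4ccccc4)cc3o2)cc(C#C[Li])c1OC | intermediate (not isolated)
9 | lithium ynolate (lithium 2-arylethynolate of unit 1) | COc1cc(-c2cc(=O)c3c(OCc4ccccc4)cc(OCc4ccccc4)cc3o2)cc(C#CO[Li])c1OC | intermediate (not isolated)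
10 | 5,7-bis(benzyloxy)-2-{3,4-dimethoxy-5-[(triisopropylsiloxy)ethynyl]phenyl}chromen-4-one | COc1cc(-c2cc(=O)c3c(OCc4ccccc4)cc(OCc4ccccc4)cc3o2)cc(C#CO[Si](C(C)C)(C(C)C)C(C)C)c1OC | intermediate
11 | 3-ethoxycyclobut-2-en-1-one | CCOC1=CC(=O)C1 | starting material
12 | 3-ethoxybuta-1,3-dien-1-one (ethoxyvinylketene) | CCOC(=C)C=C=O | intermediate (not isolated)
13 | 2-aryl-4-(1-ethoxyvinyl)-3-(triisopropylsiloxy)cyclobut-2-en-1-one, aryl = ring B of unit 1, racemic | COc1cc(-c2cc(=O)c3c(OCc4ccccc4)cc(OCc4ccccc4)cc3o2)cc(C2=C(O[Si](C(C)C)(C(C)C)C(C)C)C(C(=C)OCC)C2=O)c1OC | intermediate (not isolated)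
14 | 2-aryl-5-ethoxy-3-(triisopropylsiloxy)hexa-1,3,5-trien-1-one (dienylketene, ketene carbon and vinyl group cis) | COc1cc(-c2cc(=O)c3c(OCc4ccccc4)cc(OCc4ccccc4)cc3o2)cc(C(=C=O)/C(O[Si](C(C)C)(C(C)C)C(C)C)=C\C(=C)OCC)c1OC | intermediate (not isolated)
15 | 2-aryl-5-ethoxy-3-(triisopropylsiloxy)cyclohexa-2,4-dien-1-one | COc1cc(-c2cc(=O)c3c(OCc4ccccc4)cc(OCc4ccccc4)cc3o2)cc(C2=C(O[Si](C(C)C)(C(C)C)C(C)C)C=C(OCC)CC2=O)c1OC | intermediate (not isolated)
16 | 5,7-bis(benzyloxy)-2-{3-[4-ethoxy-2-hydroxy-6-(triisopropylsiloxy)phenyl]-4,5-dimethoxyphenyl}chromen-4-one | COc1cc(-c2cc(=O)c3c(OCc4ccccc4)cc(OCc4ccccc4)cc3o2)cc(-c2c(O)cc(OCC)cc2O[Si](C(C)C)(C(C)C)C(C)C)c1OC | intermediate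
17 | 5,7-bis(benzyloxy)-2-{3-[4-ethoxy-3-formyl-2-hydroxy-6-(triisopropylsiloxy)phenyl]-4,5-dimethoxyphenyl}chromen-4-one | COc1cc(-c2cc(=O)c3c(OCc4ccccc4)cc(OCc4ccccc4)cc3o2)cc(-c2c(O)c(C=O)c(OCC)cc2O[Si](C(C)C)(C(C)C)C(C)C)c1OC | intermediate
18 | 1-(benzyloxy)-4-ethynylbenzene | C#Cc1ccc(OCc2ccccc2)cc1 | starting material
19 | propargylic alcohol: ring D of 17 with CH(OH)C≡C(4-benzyloxyphenyl) at C4a'', racemic | COc1cc(-c2cc(=O)c3c(OCc4ccccc4)cc(OCc4ccccc4)cc3o2)cc(-c2c(O)c(C(O)C#Cc3ccc(OCc4ccccc4)cc3)c(OCC)cc2O[Si](C(C)C)(C(C)C)C(C)C)c1OC | intermediate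
20 | ynone: ring D with C(=O)C≡C(4-benzyloxyphenyl) at C4a'' | COc1cc(-c2cc(=O)c3c(OCc4ccccc4)cc(OCc4ccccc4)cc3o2)cc(-c2c(O)c(C(=O)C#Cc3ccc(OCc4ccccc4)cc3)c(OCC)cc2O[Si](C(C)C)(C(C)C)C(C)C)c1OC | intermediate
21 | β-(diethylamino)enone from 20 | COc1cc(-c2cc(=O)c3c(OCc4ccccc4)cc(OCc4ccccc4)cc3o2)cc(-c2c(O)c(C(=O)C=C(N(CC)CC)c3ccc(OCc4ccccc4)cc3)c(OCC)cc2O[Si](C(C)C)(C(C)C)C(C)C)c1OC | intermediate (not isolated)
22 | 5,7-bis(benzyloxy)-2-{3-[2-(4-benzyloxyphenyl)-5-ethoxy-4-oxo-7-(triisopropylsiloxy)chromen-8-yl]-4,5-dimethoxyphenyl}chromen-4-one | COc1cc(-c2cc(=O)c3c(OCc4ccccc4)cc(OCc4ccccc4)cc3o2)cc(-c2c(O[Si](C(C)C)(C(C)C)C(C)C)cc(OCC)c3c(=O)cc(-c4ccc(OCc5ccccc5)cc4)oc23)c1OC | intermediate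
23 | 5,7-bis(benzyloxy)-2-{3-[2-(4-benzyloxyphenyl)-5-ethoxy-7-hydroxy-4-oxochromen-8-yl]-4,5-dimethoxyphenyl}chromen-4-one | COc1cc(-c2cc(=O)c3c(OCc4ccccc4)cc(OCc4ccccc4)cc3o2)cc(-c2c(O)cc(OCC)c3c(=O)cc(-c4ccc(OCc5ccccc5)cc4)oc23)c1OC | intermediate
24 | 5'-methoxybilobetin | COc1cc(-c2cc(=O)c3c(O)cc(O)cc3o2)cc(-c2c(O)cc(O)c3c(=O)cc(-c4ccc(O)cc4)oc23)c1OC | target

**Count**

Total steps: 13. Longest linear sequence: 13 steps (1 → 24); 3, 11 and 18 enter as purchased compounds.

**Steps most likely to fail**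

1. Step 7. The push–pull cyclobutenone 11 may open too slowly at temperatures the ynol ether tolerates, the ketene may acylate the product phenol or oligomerize, and the silyl group of 10 may migrate from oxygen to carbon on prolonged heating. The fallback sets out from 10 and comes back at 16. Ketene 12 would be generated at 0 °C to room temperature by 1,4-dehydrochlorination of (E)-3-ethoxybut-2-enoyl chloride F1 (from (E)-3-ethoxybut-2-enoic acid and oxalyl chloride) with Et3N in the presence of 10. The ketene–ynol ether [2+2] would then give vinylcyclobutenone 13 with no cyclobutenone opening needed and no phenol present to be acylated. Brief warming of 13 in toluene (four-electron opening, six-electron closure) should give 16.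

2. Step 6. The lithium acetylide may add to the chromone carbonyl of a second molecule, or the peroxide may attack the pyranone, before oxygen transfer to the acetylide is complete. The fallback sets out from 5 and 2 and comes back at 24; it gives up the benzannulation for a Suzuki–Miyaura union of two flavones.
   - Miyaura borylation of 5 (B2pin2, PdCl2(dppf), KOAc, dioxane, 90 °C) should give 5,7-bis(benzyloxy)-2-[3,4-dimethoxy-5-(4,4,5,5-tetramethyl-1,3,2-dioxaborolan-2-yl)phenyl]chromen-4-one F2.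
   - Iodination of 2 ortho to its free hydroxyl (N-iodosuccinimide, CH2Cl2) should give 1-[4,6-bis(benzyloxy)-2-hydroxy-3-iodophenyl]ethanone F3.
   - Claisen–Schmidt condensation with 4-(benzyloxy)benzaldehyde should give (E)-1-[4,6-bis(benzyloxy)-2-hydroxy-3-iodophenyl]-3-[4-(benzyloxy)phenyl]prop-2-en-1-one F4.
   - I2/DMSO closure should give 5,7-bis(benzyloxy)-2-[4-(benzyloxy)phenyl]-8-iodochromen-4-one F5.
   - Coupling of F2 with F5 (Pd(PPh3)4, K2CO3, DMF/H2O, 90 °C) should give 5,7,5'',7'',4'''-penta-O-benzyl-5'-methoxybilobetin F6, and BCl3 with pentamethylbenzene at −78 °C should then give 24.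

3. Step 13. Cleavage of the chelated ethyl ether may lag behind debenzylation, and forcing it may start demethylation of the vicinal methoxy groups of ring B. The fallback sets out from 23 and comes back at 24, and separates the two events. Hydrogenolysis (H2, Pd/C, THF/MeOH) should remove the three benzyl groups to give 5''-O-ethyl-5'-methoxybilobetin F7. Chelation-directed de-ethylation of the peri ether with AlCl3 in MeCN, a reagent that spares non-chelated methyl ethers, should then give 24.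

**Further compounds**

F1 | step 7 | (E)-3-ethoxybut-2-enoyl chloride | CCO/C(C)=C/C(Cl)=O
F2 | step 6 | 5,7-bis(benzyloxy)-2-[3,4-dimethoxy-5-(4,4,5,5-tetramethyl-1,3,2-dioxaborolan-2-yl)phenyl]chromen-4-one | COc1cc(-c2cc(=O)c3c(OCc4ccccc4)cc(OCc4ccccc4)cc3o2)cc(B2OC(C)(C)C(C)(C)O2)c1OC
F3 | step 6 | 1-[4,6-bis(benzyloxy)-2-hydroxy-3-iodophenyl]ethanone | CC(=O)c1c(O)c(I)c(OCc2ccccc2)cc1OCc1ccccc1
F4 | step 6 | (E)-1-[4,6-bis(benzyloxy)-2-hydroxy-3-iodophenyl]-3-[4-(benzyloxy)phenyl]prop-2-en-1-one | O=C(/C=C/c1ccc(OCc2ccccc2)cc1)c1c(O)c(I)c(OCc2ccccc2)cc1OCc1ccccc1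
F5 | step 6 | 5,7-bis(benzyloxy)-2-[4-(benzyloxy)phenyl]-8-iodochromen-4-one | O=c1cc(-c2ccc(OCc3ccccc3)cc2)oc2c(I)c(OCc3ccccc3)cc(OCc3ccccc3)c12
F6 | step 6 | 5,7,5'',7'',4'''-penta-O-benzyl-5'-methoxybilobetin | COc1cc(-c2cc(=O)c3c(OCc4ccccc4)cc(OCc4ccccc4)cc3o2)cc(-c2c(OCc3ccccc3)cc(OCc3ccccc3)c3c(=O)cc(-c4ccc(OCc5ccccc5)cc4)oc23)c1OC
F7 | step 13 | 5''-O-ethyl-5'-methoxybilobetin | COc1cc(-c2cc(=O)c3c(O)cc(O)cc3o2)cc(-c2c(O)cc(OCC)c3c(=O)cc(-c4ccc(O)cc4)oc23)c1OC
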